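The ten-membered carbocycle is made by contracting a twelve-membered ring across the C7–C8 bond (germacrane numbering). The target hides a γ,δ-unsaturated ketone retron, C9(=O)–C8–C7–C11=C13: the angelate carbon C9 and the ring-fusion carbon C7 of the ten-membered ring, joined by C8, plus the exocyclic methylene of the γ-lactone. A Claisen rearrangement of the macrocyclic allyl vinyl ether 27, a 2-methylene-oxacyclododecadiene made by Tebbe methylenation of macrolactone 26, forms C7–C8, expels O, C13 and C11 from the ring, relays C6 to C7, and unveils the C9 ketone and the C11=C13 methylene together. C6 and C3 (CBS) and C10 (oxazolidinone auxiliary) are set earlier; C9 follows by ketone reduction.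

Key step: step 18

Remark on labels: C1–C15 are germacrane locants. C3 bears the acetate, C4=C5 is the ring alkene (C15 its methyl), C6 is the lactone O–CH, C7 the ring-fusion CH, C8 the ring CH2 next to it, C9 bears the angelate, C10 bears the methyl C14, C11=C13 is the exocyclic methylene and C12 the lactone carbonyl. TBS = tert-butyldimethylsilyl, TES = triethylsilyl.
Assumption: 1,3-dihydroxyacetone is bought as its dimer and reacts as the monomer.

Step 1
Reactants: 1 1,3-dihydroxyacetone; 2 ethyl (triphenylphosphoranylidene)acetate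
Product: 4 4-(hydroxymethyl)furan-2(5H)-one, via hydroxy ester 3 (not isolated)
Conditions: CH2Cl2, 23 °C
Reagents that add atoms: none
Why: Wittig olefination of the ketone; the two CH2OH groups of 3 are equivalent, so one is always cis to the ester and lactonises, which from here on distinguishes the ring CH2O carbon (cis to the carbonyl carbon, future C13) from the exocyclic one (future C12).

Step 2
Reactants: 4 4-(hydroxymethyl)furan-2(5H)-one
Product: 5 4-{[(tert-butyldimethylsilyl)oxy]methyl}furan-2(5H)-one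
Conditions: TBSCl, imidazole, DMF, 0 → 23 °C
Reagents that add atoms: tert-butyldimethylsilyl chloride, CC(C)(C)[Si](C)(C)Cl
Why: Standard silylation of the primary alcohol (future C12–O), which stays protected until the end.

Step 3
Reactants: 5 TBS-protected butenolide
Product: 7 (E)-3-{[(tert-butyldimethylsilyl)oxy]methyl}-N-methoxy-N-methyl-4-[(triethylsilyl)oxy]but-2-enamide, via hydroxy amide 6 (not isolated)
Conditions: MeNHOMe·HCl, i-PrMgCl, THF, −20 °C; then TESCl, DMAP (cat.), −20 → 23 °C
Reagents that add atoms: N,O-dimethylhydroxylamine hydrochloride, CNOC.Cl; chlorotriethylsilane, CC[Si](Cl)(CC)CC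
Why: Weinreb aminolysis of the lactone by the chloromagnesium amide opens the ring with the alkene geometry fixed by the ring (amide carbonyl cis to the released CH2OH), and silylation in the same flask prevents relactonisation.

Step 4
Reactants: 7 TES-protected Weinreb amide; 8 1-propynylmagnesium bromide
Product: 9 (E)-1-[(tert-butyldimethylsilyl)oxy]-2-{[(triethylsilyl)oxy]methyl}hept-2-en-5-yn-4-one
Conditions: THF, −20 → 0 °C; aq. NH4Cl
Reagents that add atoms: none
Why: Weinreb ketone synthesis; the chelated tetrahedral intermediate survives until work-up, so the addition stops at the ynone.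

Step 5
Reactants: 9 ynone
Product: 10 (2E,4S)-1-[(tert-butyldimethylsilyl)oxy]-2-{[(triethylsilyl)oxy]methyl}hept-2-en-5-yn-4-ol
Conditions: (S)-Me-CBS (20 mol %), catecholborane, toluene, −78 °C
Reagents that add atoms: none
Why: CBS reduction in which the β,β-disubstituted alkenyl group acts as the large and the slim propynyl group as the small substituent, so the (S)-catalyst should give the (4S)-alcohol, which is the C6 arrangement of the target (labelled 6R there only because the CIP priorities change).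

Step 6
Reactants: 10 propargylic alcohol
Product: 11 (2E,4S,5Z)-1-[(tert-butyldimethylsilyl)oxy]-6-iodo-2-{[(triethylsilyl)oxy]methyl}hepta-2,5-dien-4-ol
Conditions: Red-Al, THF, 0 → 23 °C; EtOAc; then I2, THF, −78 °C
Reagents that add atoms: iodine, II
Why: Alkoxide-directed trans-hydroalumination puts H on the proximal alkyne carbon (C5) and Al on the distal one (C4) cis to the carbinol, and iodinolysis with retention gives the Z-vinyl iodide whose C–I bond marks the later C3–C4 bond cis to C6.

Step 7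
Reactants: 11 Z-iodo dienol
Product: 12 (2E,4S,5Z)-1,4-bis[(tert-butyldimethylsilyl)oxy]-6-iodo-2-{[(triethylsilyl)oxy]methyl}hepta-2,5-diene
Conditions: TBSOTf, 2,6-lutidine, CH2Cl2, −78 °C
Reagents that add atoms: tert-butyldimethylsilyl triflate, CC(C)(C)[Si](C)(C)OS(=O)(=O)C(F)(F)F
Why: Silylation of the bis-allylic alcohol under basic, non-ionising conditions; the OTBS group is later the control element at C6.

Step 8
Reactants: 13 (S)-4-benzyl-3-propionyloxazolidin-2-one; 14 tert-butyl acrylate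
Product: 15 tert-butyl (R)-5-[(S)-4-benzyl-2-oxooxazolidin-3-yl]-4-methyl-5-oxopentanoate
Conditions: TiCl4, i-Pr2NEt, CH2Cl2, 0 °C; then 14, 0 °C
Reagents that add atoms: none
Why: Michael addition of the chelated Z-chlorotitanium enolate of the N-propionyl oxazolidinone; the acrylate approaches the face opposite the benzyl group, which sets C10 as R.

Step 9
Reactants: 15 Michael adduct
Product: 16 (R)-5-[(S)-4-benzyl-2-oxooxazolidin-3-yl]-4-methyl-5-oxopentanoic acid
Conditions: TFA, CH2Cl2, 0 → 23 °C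
Reagents that add atoms: none
Why: Acidolysis of the tert-butyl ester through the tert-butyl cation leaves the imide and C10 untouched.

Step 10
Reactants: 16 imide acid
Product: 17 (R)-5-[(S)-4-benzyl-2-oxooxazolidin-3-yl]-4-methyl-5-oxopentanoyl chloride
Conditions: (COCl)2, DMF (cat.), CH2Cl2, 0 → 23 °C
Reagents that add atoms: oxalyl chloride, ClC(=O)C(=O)Cl
Why: Vilsmeier-type acid chloride formation under neutral conditions; C10 is γ to the new acyl chloride and cannot epimerise.

Step 11
Reactants: 12 Z-vinyl iodide; 17 acid chloride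
Product: 20 (S)-4-benzyl-3-[(2R,6Z,8S,9E)-8,11-bis{[tert-butyldimethylsilyl]oxy}-2,6-dimethyl-5-oxo-10-{[(triethylsilyl)oxy]methyl}undeca-6,9-dienoyl]oxazolidin-2-one, via vinyllithium 18 (not isolated), via vinylzinc chloride 19 (not isolated)
Conditions: t-BuLi (2.1 equiv), Et2O, −78 °C; ZnCl2, THF, −78 → 0 °C; then 17, Pd(PPh3)4 (5 mol %), 0 → 23 °C
Reagents that add atoms: none
Why: I/Li exchange and transmetalation to zinc go with retention (at −78 °C the TBS group is too slow for a 1,4 O→C silyl shift), and the Negishi acylation couples the alkenylzinc with the acid chloride only, so the Z-enone with C3 cis to C6 should result with the imide intact.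

Step 12
Reactants: 20 Z-enone
Product: 21 (S)-4-benzyl-3-[(2R,5S,6Z,8S,9E)-8,11-bis{[tert-butyldimethylsilyl]oxy}-5-hydroxy-2,6-dimethyl-10-{[(triethylsilyl)oxy]methyl}undeca-6,9-dienoyl]oxazolidin-2-one
Conditions: (R)-Me-CBS (30 mol %), catecholborane, toluene, −78 → −40 °C
Reagents that add atoms: none
Why: CBS 1,2-reduction with the α-methyl alkenyl group as the large and the CH2 chain as the small substituent, so the (R)-catalyst should give the (5S)-alcohol, which is C3 of the target, without touching the imide.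

Step 13
Reactants: 21 allylic alcohol
Product: 22 (S)-4-benzyl-3-[(2R,5S,6Z,8S,9E)-5,8,11-tris{[tert-butyldimethylsilyl]oxy}-2,6-dimethyl-10-{[(triethylsilyl)oxy]methyl}undeca-6,9-dienoyl]oxazolidin-2-one
Conditions: TBSOTf, 2,6-lutidine, CH2Cl2, −78 °C (crude 21, used at once)
Reagents that add atoms: tert-butyldimethylsilyl triflate, CC(C)(C)[Si](C)(C)OS(=O)(=O)C(F)(F)F
Why: Fast silylation of the allylic alcohol before it can lactonise onto the activated imide carbonyl.

Step 14
Reactants: 22 tris-TBS TES ether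
Product: 23 (S)-4-benzyl-3-[(2R,5S,6Z,8S,9E)-5,8,11-tris{[tert-butyldimethylsilyl]oxy}-10-(hydroxymethyl)-2,6-dimethylundeca-6,9-dienoyl]oxazolidin-2-one
Conditions: PPTS (cat.), MeOH/CH2Cl2 (1:1), 0 °C
Reagents that add atoms: none
Why: Acid-catalysed methanolysis removes the primary TES ether much faster than any of the three TBS ethers and frees C13–OH only.

Step 15
Reactants: 23 hydroxy imide
Product: 24 (2R,5S,6Z,8S,9E)-5,8,11-tris[(tert-butyldimethylsilyl)oxy]-10-(hydroxymethyl)-2,6-dimethylundeca-6,9-dienoic acid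
Conditions: LiOH, H2O2, THF/H2O (3:1), 0 °C; aq. Na2SO3; HCl to pH 4
Reagents that add atoms: lithium hydroperoxide (from LiOH and H2O2), [Li+].[O-]O
Why: Hydroperoxide attacks the exocyclic imide carbonyl selectively, releasing the auxiliary without epimerising C10.

Step 16
Reactants: 24 seco acid
Product: 26 (3R,6S,7Z,9S,10E)-6,9-bis[(tert-butyldimethylsilyl)oxy]-11-{[(tert-butyldimethylsilyl)oxy]methyl}-3,7-dimethyl-1-oxacyclododeca-7,10-dien-2-one (ring bonds cis at both alkenes), via mixed anhydride 25 (not isolated)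
Conditions: 2,4,6-trichlorobenzoyl chloride, Et3N, THF, 23 °C; then slow addition to DMAP, toluene (1 mM), 60 °C
Reagents that add atoms: none
Why: Yamaguchi macrolactonisation; C13–OH is the only free hydroxyl and the two ring-cis alkenes fold the chain, so the 12-membered lactone should close at high dilution.

Step 17
Reactants: 26 macrolactone
Product: 27 (3R,6S,7Z,9S,10E)-6,9-bis[(tert-butyldimethylsilyl)oxy]-11-{[(tert-butyldimethylsilyl)oxy]methyl}-3,7-dimethyl-2-methylene-1-oxacyclododeca-7,10-diene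
Conditions: Tebbe reagent, pyridine, THF/toluene, −40 → 0 °C; aq. NaOH; filtration through basic alumina
Reagents that add atoms: Tebbe reagent, C[Al-]1(C)C[Ti](C2C=CC=C2)(C2C=CC=C2)[Cl+]1
Why: Tebbe methylenation (titanocene methylidene, [2+2] then cycloreversion) of the only carbonyl group in the molecule under non-basic conditions that leave C10 intact.

Step 18
Reactants: 27 macrocyclic allyl vinyl ether
Product: 28 (2R,5S,6Z,8R,9S)-5,8-bis[(tert-butyldimethylsilyl)oxy]-9-{3-[(tert-butyldimethylsilyl)oxy]prop-1-en-2-yl}-2,6-dimethylcyclodec-6-en-1-one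
Conditions: o-xylene, base-washed sealed tube, BHT (trace), 150 °C
Reagents that add atoms: none
Why: Thermal [3,3]-sigmatropic (Claisen) rearrangement of the allyl vinyl ether C8=C9–O–C13–C11=C7 that is part of the 12-membered ring; the closest known reaction type is the ring-contracting Claisen rearrangement of exocyclic enol ethers obtained from macrolactones by Tebbe methylenation. The ten-membered ring closes by suprafacial C8–C7 bonding through a six-membered chair-like transition state while the C13–O bond breaks, so that O, C13 and C11 leave the ring and C8 enters it (12 → 10). C7 is the only new stereocentre and is controlled by C6: to avoid A(1,3) strain with the cis C13H2 group the C6–H bond lies in the plane of C7=C11, which puts C5 (the ring arm that carries the vinyl ether) and the OTBS group on opposite faces, and C8 bonds on the C5 face, anti to the C6–O bond, which corresponds to the trans-fused lactone. The step needs this π-facial selectivity and an intact exocyclic enol ether (an acid-induced shift of C8=C9 to C9=C10 would reroute bond formation to C10); the first is secured by the ring-cis C7=C11 alkene and the bulky silyl ether at C6, the second by strictly acid-free conditions. The same event delivers the C9 ketone and the exocyclic C11=C13 methylene.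

Step 19
Reactants: 28 cyclodecenone
Product: 29 (1S,2R,5S,6Z,8R,9S)-5,8-bis[(tert-butyldimethylsilyl)oxy]-9-{3-[(tert-butyldimethylsilyl)oxy]prop-1-en-2-yl}-2,6-dimethylcyclodec-6-en-1-ol
Conditions: L-Selectride, THF, −78 °C; aq. NH4Cl
Reagents that add atoms: none
Why: Felkin–Anh reduction by a bulky hydride from the ring periphery: with the C10–C1 ring bond perpendicular to the carbonyl and anti to the hydride, which passes H-10 and not the C14 methyl, the new C9–O bond should end up cis to the C10 methyl (9S).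

Step 20
Reactants: 29 cyclodecenol; 30 angelic acid
Product: 32 (1S,2R,5S,6Z,8R,9S)-5,8-bis[(tert-butyldimethylsilyl)oxy]-9-{3-[(tert-butyldimethylsilyl)oxy]prop-1-en-2-yl}-2,6-dimethylcyclodec-6-en-1-yl (Z)-2-methylbut-2-enoate, via angeloyl mixed anhydride 31 (not isolated)
Conditions: 30, 2,4,6-trichlorobenzoyl chloride, Et3N, toluene, 23 °C; then 29, toluene, 80 °C
Reagents that add atoms: none
Why: Yamaguchi-type esterification with the preformed mixed anhydride and no DMAP acylates the hindered alcohol with retention at C9 and avoids Z→E isomerisation of the angelate to the tiglate.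

Step 21
Reactants: 32 angelate tris-silyl ether
Product: 33 (1S,2R,5S,6Z,8R,9S)-5,8-dihydroxy-9-(3-hydroxyprop-1-en-2-yl)-2,6-dimethylcyclodec-6-en-1-yl (Z)-2-methylbut-2-enoate
Conditions: HF·pyridine, pyridine, THF, 0 → 23 °C
Reagents that add atoms: none
Why: Buffered fluoride cleaves the three Si–O bonds; the angelate and the allylic alcohols tolerate these mildly acidic conditions.

Step 22
Reactants: 33 triol
Product: 36 (3S,6R,7S,9S,10R)-9-angeloyloxy-3-hydroxygermacra-4(Z),11(13)-dien-12,6-olide, via hydroxy enal 34 (not isolated), via lactol 35 (not isolated)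
Conditions: TEMPO (20 mol %), PhI(OAc)2 (2.5 equiv), CH2Cl2, 23 °C
Reagents that add atoms: none
Why: Oxoammonium oxidation prefers the primary allylic alcohol; the enal is trapped by C6–OH as the γ-lactol, which is oxidised to the α-methylene lactone, while the secondary C3–OH reacts more slowly and should remain.

Step 23
Reactants: 36 hydroxy lactone
Product: 37 (3S,6R,7S,9S,10R)-3-acetoxy-9-angeloyloxygermacra-4(Z),11(13)-dien-12,6-olide (CNP0173235.1)
Conditions: Ac2O, pyridine, DMAP (cat.), CH2Cl2, 0 °C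
Reagents that add atoms: acetic anhydride, CC(=O)OC(C)=O
Why: Acylation of the remaining secondary alcohol with retention at C3.

Compound list
1 | 1,3-dihydroxyacetone (commercial as dimer) | O=C(CO)CO | starting material
2 | ethyl (triphenylphosphoranylidene)acetate | CCOC(=O)C=P(c1ccccc1)(c1ccccc1)c1ccccc1 | starting material
3 | ethyl 4-hydroxy-3-(hydroxymethyl)but-2-enoate (not isolated) | CCOC(=O)C=C(CO)CO | intermediate
4 | 4-(hydroxymethyl)furan-2(5H)-one | O=C1C=C(CO)CO1 | intermediate
5 | 4-{[(tert-butyldimethylsilyl)oxy]methyl}furan-2(5H)-one | O=C1C=C(CO[Si](C)(C)C(C)(C)C)CO1 | intermediate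
6 | (E)-3-{[(tert-butyldimethylsilyl)oxy]methyl}-4-hydroxy-N-methoxy-N-methylbut-2-enamide (amide C=O cis to CH2OH; not isolated) | CON(C)C(=O)/C=C(/CO[Si](C)(C)C(C)(C)C)CO | intermediate
7 | (E)-3-{[(tert-butyldimethylsilyl)oxy]methyl}-N-methoxy-N-methyl-4-[(triethylsilyl)oxy]but-2-enamide (amide C=O cis to CH2OTES) | CON(C)C(=O)/C=C(/CO[Si](C)(C)C(C)(C)C)CO[Si](CC)(CC)CC | intermediate
8 | 1-propynylmagnesium bromide | CC#C[Mg]Br | starting material
9 | (E)-1-[(tert-butyldimethylsilyl)oxy]-2-{[(triethylsilyl)oxy]methyl}hept-2-en-5-yn-4-one | CC#CC(=O)/C=C(/CO[Si](C)(C)C(C)(C)C)CO[Si](CC)(CC)CC | intermediate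
10 | (2E,4S)-1-[(tert-butyldimethylsilyl)oxy]-2-{[(triethylsilyl)oxy]methyl}hept-2-en-5-yn-4-ol | CC#C[C@@H](O)/C=C(/CO[Si](C)(C)C(C)(C)C)CO[Si](CC)(CC)CC | intermediate
11 | (2E,4S,5Z)-1-[(tert-butyldimethylsilyl)oxy]-6-iodo-2-{[(triethylsilyl)oxy]methyl}hepta-2,5-dien-4-ol | C/C(I)=C/[C@@H](O)/C=C(/CO[Si](C)(C)C(C)(C)C)CO[Si](CC)(CC)CC | intermediate
12 | (2E,4S,5Z)-1,4-bis[(tert-butyldimethylsilyl)oxy]-6-iodo-2-{[(triethylsilyl)oxy]methyl}hepta-2,5-diene | C/C(I)=C/[C@@H](O[Si](C)(C)C(C)(C)C)/C=C(/CO[Si](C)(C)C(C)(C)C)CO[Si](CC)(CC)CC | intermediate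
13 | (S)-4-benzyl-3-propionyloxazolidin-2-one | CCC(=O)N1[C@@H](Cc2ccccc2)COC1=O | starting material
14 | tert-butyl acrylate | C=CC(=O)OC(C)(C)C | starting material
15 | tert-butyl (R)-5-[(S)-4-benzyl-2-oxooxazolidin-3-yl]-4-methyl-5-oxopentanoate | CC(C)(C)OC(=O)CC[C@@H](C)C(=O)N1[C@@H](Cc2ccccc2)COC1=O | intermediate
16 | (R)-5-[(S)-4-benzyl-2-oxooxazolidin-3-yl]-4-methyl-5-oxopentanoic acid | OC(=O)CC[C@@H](C)C(=O)N1[C@@H](Cc2ccccc2)COC1=O | intermediate
17 | (R)-5-[(S)-4-benzyl-2-oxooxazolidin-3-yl]-4-methyl-5-oxopentanoyl chloride | ClC(=O)CC[C@@H](C)C(=O)N1[C@@H](Cc2ccccc2)COC1=O | intermediate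
18 | (Z)-alkenyllithium from 12 (Li in place of I; not isolated) | C/C([Li])=C/[C@@H](O[Si](C)(C)C(C)(C)C)/C=C(/CO[Si](C)(C)C(C)(C)C)CO[Si](CC)(CC)CC | intermediate
19 | (Z)-alkenylzinc chloride from 12 (ZnCl in place of I; not isolated) | C/C([Zn]Cl)=C/[C@@H](O[Si](C)(C)C(C)(C)C)/C=C(/CO[Si](C)(C)C(C)(C)C)CO[Si](CC)(CC)CC | intermediate
20 | (S)-4-benzyl-3-[(2R,6Z,8S,9E)-8,11-bis{[tert-butyldimethylsilyl]oxy}-2,6-dimethyl-5-oxo-10-{[(triethylsilyl)oxy]methyl}undeca-6,9-dienoyl]oxazolidin-2-one | O=C(N1[C@@H](Cc2ccccc2)COC1=O)[C@H](C)CCC(=O)/C(C)=C\[C@@H](O[Si](C)(C)C(C)(C)C)/C=C(/CO[Si](C)(C)C(C)(C)C)CO[Si](CC)(CC)CC | intermediate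
21 | (S)-4-benzyl-3-[(2R,5S,6Z,8S,9E)-8,11-bis{[tert-butyldimethylsilyl]oxy}-5-hydroxy-2,6-dimethyl-10-{[(triethylsilyl)oxy]methyl}undeca-6,9-dienoyl]oxazolidin-2-one | O=C(N1[C@@H](Cc2ccccc2)COC1=O)[C@H](C)CC[C@H](O)/C(C)=C\[C@@H](O[Si](C)(C)C(C)(C)C)/C=C(/CO[Si](C)(C)C(C)(C)C)CO[Si](CC)(CC)CC | intermediate
22 | (S)-4-benzyl-3-[(2R,5S,6Z,8S,9E)-5,8,11-tris{[tert-butyldimethylsilyl]oxy}-2,6-dimethyl-10-{[(triethylsilyl)oxy]methyl}undeca-6,9-dienoyl]oxazolidin-2-one | O=C(N1[C@@H](Cc2ccccc2)COC1=O)[C@H](C)CC[C@H](O[Si](C)(C)C(C)(C)C)/C(C)=C\[C@@H](O[Si](C)(C)C(C)(C)C)/C=C(/CO[Si](C)(C)C(C)(C)C)CO[Si](CC)(CC)CC | intermediate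
23 | (S)-4-benzyl-3-[(2R,5S,6Z,8S,9E)-5,8,11-tris{[tert-butyldimethylsilyl]oxy}-10-(hydroxymethyl)-2,6-dimethylundeca-6,9-dienoyl]oxazolidin-2-one | O=C(N1[C@@H](Cc2ccccc2)COC1=O)[C@H](C)CC[C@H](O[Si](C)(C)C(C)(C)C)/C(C)=C\[C@@H](O[Si](C)(C)C(C)(C)C)/C=C(/CO[Si](C)(C)C(C)(C)C)CO | intermediate
24 | (2R,5S,6Z,8S,9E)-5,8,11-tris[(tert-butyldimethylsilyl)oxy]-10-(hydroxymethyl)-2,6-dimethylundeca-6,9-dienoic acid | OC(=O)[C@H](C)CC[C@H](O[Si](C)(C)C(C)(C)C)/C(C)=C\[C@@H](O[Si](C)(C)C(C)(C)C)/C=C(/CO[Si](C)(C)C(C)(C)C)CO | intermediate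
25 | mixed anhydride of 24 with 2,4,6-trichlorobenzoic acid (not isolated) | O=C(OC(=O)c1c(Cl)cc(Cl)cc1Cl)[C@H](C)CC[C@H](O[Si](C)(C)C(C)(C)C)/C(C)=C\[C@@H](O[Si](C)(C)C(C)(C)C)/C=C(/CO[Si](C)(C)C(C)(C)C)CO | intermediate
26 | (3R,6S,7Z,9S,10E)-6,9-bis[(tert-butyldimethylsilyl)oxy]-11-{[(tert-butyldimethylsilyl)oxy]methyl}-3,7-dimethyl-1-oxacyclododeca-7,10-dien-2-one | O=C1[C@H](C)CC[C@H](O[Si](C)(C)C(C)(C)C)/C(C)=C\[C@@H](O[Si](C)(C)C(C)(C)C)/C=C(/CO[Si](C)(C)C(C)(C)C)CO1 | intermediate
27 | (3R,6S,7Z,9S,10E)-6,9-bis[(tert-butyldimethylsilyl)oxy]-11-{[(tert-butyldimethylsilyl)oxy]methyl}-3,7-dimethyl-2-methylene-1-oxacyclododeca-7,10-diene | C=C1[C@H](C)CC[C@H](O[Si](C)(C)C(C)(C)C)/C(C)=C\[C@@H](O[Si](C)(C)C(C)(C)C)/C=C(/CO[Si](C)(C)C(C)(C)C)CO1 | intermediate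
28 | (2R,5S,6Z,8R,9S)-5,8-bis[(tert-butyldimethylsilyl)oxy]-9-{3-[(tert-butyldimethylsilyl)oxy]prop-1-en-2-yl}-2,6-dimethylcyclodec-6-en-1-one | C=C(CO[Si](C)(C)C(C)(C)C)[C@@H]1CC(=O)[C@H](C)CC[C@H](O[Si](C)(C)C(C)(C)C)/C(C)=C\[C@H]1O[Si](C)(C)C(C)(C)C | intermediate
29 | (1S,2R,5S,6Z,8R,9S)-5,8-bis[(tert-butyldimethylsilyl)oxy]-9-{3-[(tert-butyldimethylsilyl)oxy]prop-1-en-2-yl}-2,6-dimethylcyclodec-6-en-1-ol | C=C(CO[Si](C)(C)C(C)(C)C)[C@@H]1C[C@H](O)[C@H](C)CC[C@H](O[Si](C)(C)C(C)(C)C)/C(C)=C\[C@H]1O[Si](C)(C)C(C)(C)C | intermediate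
30 | angelic acid, (Z)-2-methylbut-2-enoic acid | C/C=C(/C)C(=O)O | starting material
31 | angelic 2,4,6-trichlorobenzoic anhydride (not isolated) | C/C=C(/C)C(=O)OC(=O)c1c(Cl)cc(Cl)cc1Cl | intermediate
32 | (1S,2R,5S,6Z,8R,9S)-5,8-bis[(tert-butyldimethylsilyl)oxy]-9-{3-[(tert-butyldimethylsilyl)oxy]prop-1-en-2-yl}-2,6-dimethylcyclodec-6-en-1-yl (Z)-2-methylbut-2-enoate | C=C(CO[Si](C)(C)C(C)(C)C)[C@@H]1C[C@H](OC(=O)/C(C)=C\C)[C@H](C)CC[C@H](O[Si](C)(C)C(C)(C)C)/C(C)=C\[C@H]1O[Si](C)(C)C(C)(C)C | intermediate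
33 | (1S,2R,5S,6Z,8R,9S)-5,8-dihydroxy-9-(3-hydroxyprop-1-en-2-yl)-2,6-dimethylcyclodec-6-en-1-yl (Z)-2-methylbut-2-enoate | C=C(CO)[C@@H]1C[C@H](OC(=O)/C(C)=C\C)[C@H](C)CC[C@H](O)/C(C)=C\[C@H]1O | intermediate
34 | (1S,2R,5S,6Z,8R,9S)-5,8-dihydroxy-2,6-dimethyl-9-(3-oxoprop-1-en-2-yl)cyclodec-6-en-1-yl (Z)-2-methylbut-2-enoate (not isolated) | C=C(C=O)[C@@H]1C[C@H](OC(=O)/C(C)=C\C)[C@H](C)CC[C@H](O)/C(C)=C\[C@H]1O | intermediate
35 | γ-lactol of 34 (C12 hemiacetal closed onto O-6, both anomers; not isolated) | C=C1C(O)O[C@@H]2/C=C(/C)[C@@H](O)CC[C@@H](C)[C@@H](OC(=O)/C(C)=C\C)C[C@@H]12 | intermediate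
36 | (3S,6R,7S,9S,10R)-9-angeloyloxy-3-hydroxygermacra-4(Z),11(13)-dien-12,6-olide | C=C1C(=O)O[C@@H]2/C=C(/C)[C@@H](O)CC[C@@H](C)[C@@H](OC(=O)/C(C)=C\C)C[C@@H]12 | intermediate
37 | (3S,6R,7S,9S,10R)-3-acetoxy-9-angeloyloxygermacra-4(Z),11(13)-dien-12,6-olide (CNP0173235.1) | C=C1C(=O)O[C@@H]2/C=C(/C)[C@@H](OC(C)=O)CC[C@@H](C)[C@@H](OC(=O)/C(C)=C\C)C[C@@H]12 | target

Total step count: 23 (steps 8–10 are a three-step side branch).
Longest linear sequence: 20 steps (1–7, then 11–23).

Steps most likely to fail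

Step 18 (key step). The macrocyclic transition state may not discriminate the two faces of C7 well enough. In addition, traces of acid may shift the exocyclic C8=C9 bond into the ring or hydrolyse the enol ether before the sigmatropic shift occurs at 150 °C. The fallback sets out from 27 and replaces the thermal pericyclic step by an aluminium-promoted, charge-accelerated rearrangement with i-Bu3Al (CH2Cl2, −78 → 0 °C). The Lewis acid binds the ether oxygen, the C13–O bond ionises and C7–C8 forms at low temperature in a tighter transition state, where the face anti to the C6–O bond should be preferred even more strongly. The aluminium-bound ketone 28 is not released: it is reduced in the flask by β-hydride transfer from an isobutyl group, again from the ring periphery, which should give alcohol 29 directly. The route is rejoined at 29 (before step 20). This fallback forms no compound outside the list (none, F0).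

Step 19. Hydride may be delivered to the other face of the C9 carbonyl, because the conformation of the ten-membered ring and not the Felkin preference may decide. The fallback sets out from 28, accepts that outcome and takes on the (9R)-epimeric alcohol F1. It is esterified with angelic acid 30 under Mitsunobu conditions (PPh3, DIAD, toluene, 0 → 23 °C), which installs the angelate with inversion at C9 and should give 32 directly. The route is rejoined at 32 (before step 21). If the reduction is unselective, both epimers are funnelled to 32, 29 by step 20 and F1 by this inversion.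

Step 22. Chemoselectivity may be lost on the unprotected triol: the secondary allylic hydroxyls at C3 or C6 may be oxidised before the lactol closes, or the 2-substituted acrolein may polymerise. The fallback sets out from 32 and adjusts the oxidation level of C12 before the secondary alcohols are exposed. The primary allylic TBS ether is cleaved selectively (HF·pyridine, excess pyridine, THF, 0 °C) to the C12 alcohol F2, which is oxidised with Dess–Martin periodinane to the enal F3. Pinnick oxidation (NaClO2, NaH2PO4, 2-methylbut-2-ene) then gives the acrylic acid F4. HF·pyridine removes the two secondary TBS groups to give the dihydroxy acid F5, which should lactonise onto the γ-hydroxyl at C6 (spontaneously or with PPTS) to give 36. The route is rejoined at 36 (before step 23).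

Further compounds
F0 | step 18 | none | none
F1 | step 19 | (1R,2R,5S,6Z,8R,9S)-5,8-bis[(tert-butyldimethylsilyl)oxy]-9-{3-[(tert-butyldimethylsilyl)oxy]prop-1-en-2-yl}-2,6-dimethylcyclodec-6-en-1-ol (C9 epimer of 29) | C=C(CO[Si](C)(C)C(C)(C)C)[C@@H]1C[C@@H](O)[C@H](C)CC[C@H](O[Si](C)(C)C(C)(C)C)/C(C)=C\[C@H]1O[Si](C)(C)C(C)(C)C
F2 | step 22 | 32 without its primary TBS group (free C12–OH; configuration as in 32) | C=C(CO)[C@@H]1C[C@H](OC(=O)/C(C)=C\C)[C@H](C)CC[C@H](O[Si](C)(C)C(C)(C)C)/C(C)=C\[C@H]1O[Si](C)(C)C(C)(C)C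
F3 | step 22 | enal from F2 (C12 aldehyde; configuration as in 32) | C=C(C=O)[C@@H]1C[C@H](OC(=O)/C(C)=C\C)[C@H](C)CC[C@H](O[Si](C)(C)C(C)(C)C)/C(C)=C\[C@H]1O[Si](C)(C)C(C)(C)C
F4 | step 22 | acrylic acid from F3 (C12 carboxylic acid, 3,6-bis-TBS ether; configuration as in 32) | C=C(C(=O)O)[C@@H]1C[C@H](OC(=O)/C(C)=C\C)[C@H](C)CC[C@H](O[Si](C)(C)C(C)(C)C)/C(C)=C\[C@H]1O[Si](C)(C)C(C)(C)C
F5 | step 22 | 3,6-dihydroxy acrylic acid from F4 (seco acid of 36) | C=C(C(=O)O)[C@@H]1C[C@H](OC(=O)/C(C)=C\C)[C@H](C)CC[C@H](O)/C(C)=C\[C@H]1O
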